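**Retrosynthetic overview**

1. Cembrane numbering is used: C1 carries the isopropyl group, C1=C2–C3=C4(Me) is the ring diene, C7 the acetoxy carbon, C8 the quaternary O-bearing carbon, C11=C12 the lactone alkene, C20 the lactone carbonyl on C12. The target comes from acetylation of the C7 alcohol, which comes from Corey–Bakshi–Shibata reduction of a C7 ketone.
2. Key disconnection: the C5–C6 bond of the 14-membered carbocycle, formed by a palladium-catalysed decarboxylative ring contraction of a 16-membered dienyl β-keto lactone (C5–O–CO–C6H2–C7(=O)–C8); the ester tether leaves as CO2.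
3. Enabling feature: C5 is the allylic terminus of the ring diene C1=C2–C3=C4, and C6 is the only enolisable carbon next to C7 because C8, the fusion carbon of the seven-membered lactone ring, is quaternary. One ester therefore delivers the π-pentadienyl cation and the enolate together.
4. The 16-membered lactone comes from acylketene macrolactonisation (C5–OH onto a tert-butyl β-keto ester made by Roskamp homologation of a C7 aldehyde). The ε-lactone comes from ring-closing metathesis (C11=C12) of the ester of a C7–C11 tertiary alcohol (C8 from (R)-2-methylglycidol) with a 2-substituted acrylic acid (C20, C12–C14, C1–C5).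
5. The dienyl acid comes from alkyne bromoboration, Negishi coupling (C14–C1), Suzuki coupling (C2–C3) and alkyne hydrocarboxylation (C20). Ring order: ε-lactone, then the temporary 16-membered lactone, then the 14-membered carbocycle.

Key step: step 17

Remark: (R)-2-methylglycidol, allylmagnesium bromide, prop-2-yn-1-ol, 3-methylbut-1-yne, (4-bromobut-1-yn-1-yl)trimethylsilane and tert-butyl diazoacetate are taken as commercial; the target is read as (1E,3E,11Z,7R,8S).

**Route**

Step 1
Reactants: 1 (R)-2-methylglycidol; 2 allylmagnesium bromide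
Product: 3 (2S)-2-methylhex-5-ene-1,2-diol
Conditions: 2 (2.5 equiv), CuBr·SMe2 (10 mol%), THF, −40 → 0 °C; aq. NH4Cl
Reagents that add atoms: none
Why: Copper-catalysed Grignard opening of the epoxide (SN2 at the unsubstituted CH2) leaves the quaternary carbon untouched, so the (R)-epoxide should give the (S)-diol that becomes C8 (the descriptor changes only through the CIP priorities), the first equivalent of 2 being spent on the O–H.

Step 2
Reactants: 3 (2S)-2-methylhex-5-ene-1,2-diol
Product: 4 (2S)-2-methyl-1-[(triethylsilyl)oxy]hex-5-en-2-ol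
Conditions: TESCl (1.05 equiv), imidazole, CH2Cl2, −20 °C
Reagents that add atoms: chlorotriethylsilane, CC[Si](Cl)(CC)CC
Why: Silylation is selective for the primary over the tertiary hydroxyl, leaving the C8–OH free for the later acylation.

Step 3
Reactants: 5 prop-2-yn-1-ol
Product: 7 (E)-3-iodo-2-methylprop-2-en-1-ol, via alkenylalane 6 (not isolated)
Conditions: AlMe3 (3 equiv), Cp2ZrCl2 (0.25 equiv), CH2Cl2, 0 → 23 °C; then I2, THF, −30 → 0 °C; aq. work-up
Reagents that add atoms: trimethylaluminium, C[Al](C)C; iodine, [I][I]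
Why: Negishi zirconium-catalysed carboalumination adds methyl and aluminium syn with methyl at the internal carbon, and iodinolysis with retention should fix the E geometry of the future C3=C4 bond.

Step 4
Reactants: 7 (E)-3-iodo-2-methylprop-2-en-1-ol
Product: 8 tert-butyl{[(E)-3-iodo-2-methylprop-2-en-1-yl]oxy}diphenylsilane
Conditions: TBDPSCl, imidazole, CH2Cl2, 0 → 23 °C
Reagents that add atoms: tert-butyl(chloro)diphenylsilane, CC(C)(C)[Si](Cl)(c1ccccc1)c1ccccc1
Why: Standard silylation of a primary alcohol, the robust silyl group being chosen to survive the acidic steps 9 and 12.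

Step 5
Reactants: 9 3-methylbut-1-yne
Product: 11 2-[(Z)-2-bromo-3-methylbut-1-en-1-yl]-4,4,5,5-tetramethyl-1,3,2-dioxaborolane, via alkenyldibromoborane 10 (not isolated)
Conditions: BBr3 (1.05 equiv), CH2Cl2, −78 → 23 °C; then pinacol, −78 → 23 °C
Reagents that add atoms: boron tribromide, BrB(Br)Br; pinacol, CC(C)(O)C(C)(C)O
Why: Bromoboration of a terminal alkyne is syn with bromine at the internal carbon, so the pinacol ester should carry Br (the future C14 site) cis to boron (the future C3 site) on what becomes C1=C2.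

Step 6
Reactants: 11 2-[(Z)-2-bromo-3-methylbut-1-en-1-yl]-4,4,5,5-tetramethyl-1,3,2-dioxaborolane; 12 (4-bromobut-1-yn-1-yl)trimethylsilane
Product: 14 4,4,5,5-tetramethyl-2-[(E)-2-(propan-2-yl)-6-(trimethylsilyl)hex-1-en-5-yn-1-yl]-1,3,2-dioxaborolane, via alkylzinc bromide 13 (not isolated)
Conditions: 12, Zn dust, I2 (5 mol%), DMA, 70 °C; then 11, Pd(PtBu3)2 (2 mol%), THF, 23 °C
Reagents that add atoms: none
Why: Negishi coupling takes place at the alkenyl C–Br bond with retention while the boronate is inert without base, forming the C14–C1 bond with C14 cis to boron.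

Step 7
Reactants: 14 4,4,5,5-tetramethyl-2-[(E)-2-(propan-2-yl)-6-(trimethylsilyl)hex-1-en-5-yn-1-yl]-1,3,2-dioxaborolane; 8 tert-butyl{[(E)-3-iodo-2-methylprop-2-en-1-yl]oxy}diphenylsilane
Product: 15 tert-butyl{[(2E,4E)-2-methyl-5-(propan-2-yl)-9-(trimethylsilyl)nona-2,4-dien-8-yn-1-yl]oxy}diphenylsilane
Conditions: Pd(dppf)Cl2 (5 mol%), aq. K3PO4, THF, 40 °C
Reagents that add atoms: none
Why: Suzuki–Miyaura coupling proceeds with retention at both alkenyl partners, so the C2–C3 bond should form with the (1E,3E)-diene geometry of the target already in place.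

Step 8
Reactants: 15 tert-butyl{[(2E,4E)-2-methyl-5-(propan-2-yl)-9-(trimethylsilyl)nona-2,4-dien-8-yn-1-yl]oxy}diphenylsilane
Product: 16 tert-butyl{[(2E,4E)-2-methyl-5-(propan-2-yl)nona-2,4-dien-8-yn-1-yl]oxy}diphenylsilane
Conditions: K2CO3, MeOH, 23 °C
Reagents that add atoms: none
Why: Base-mediated methanolysis cleaves only the alkynyl C–Si bond and leaves the silyl ether intact.

Step 9
Reactants: 16 tert-butyl{[(2E,4E)-2-methyl-5-(propan-2-yl)nona-2,4-dien-8-yn-1-yl]oxy}diphenylsilane
Product: 17 (5E,7E)-9-[(tert-butyldiphenylsilyl)oxy]-8-methyl-2-methylidene-5-(propan-2-yl)nona-5,7-dienoic acid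
Conditions: Pd(OAc)2 (5 mol%), Xantphos (10 mol%), HCO2H (2 equiv), Ac2O (20 mol%), toluene, 80 °C
Reagents that add atoms: formic acid, O=CO
Why: Palladium-catalysed Markovnikov hydrocarboxylation (Pd–H addition with palladium at the internal alkyne carbon, insertion of CO released from formic acid, hydrolysis of the acyl palladium) should give the 2-substituted acrylic acid, placing C20 on C12.

Step 10
Reactants: 17 (5E,7E)-9-[(tert-butyldiphenylsilyl)oxy]-8-methyl-2-methylidene-5-(propan-2-yl)nona-5,7-dienoic acid; 4 (2S)-2-methyl-1-[(triethylsilyl)oxy]hex-5-en-2-ol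
Product: 19 (2S)-2-methyl-1-[(triethylsilyl)oxy]hex-5-en-2-yl (5E,7E)-9-[(tert-butyldiphenylsilyl)oxy]-8-methyl-2-methylidene-5-(propan-2-yl)nona-5,7-dienoate, via acid chloride 18 (not isolated)
Conditions: 17, 1-chloro-N,N,2-trimethylprop-1-en-1-amine (1.2 equiv), CH2Cl2, 0 °C; then 4, DMAP (1.5 equiv), Et3N, CH2Cl2, 23 → 40 °C
Reagents that add atoms: none
Why: Neutral formation of the acid chloride followed by DMAP-mediated acylation should esterify the tertiary alcohol (the acid has no α-hydrogen, so no ketene pathway), without touching the C8 stereocentre.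

Step 11
Reactants: 19 (2S)-2-methyl-1-[(triethylsilyl)oxy]hex-5-en-2-yl (5E,7E)-9-[(tert-butyldiphenylsilyl)oxy]-8-methyl-2-methylidene-5-(propan-2-yl)nona-5,7-dienoate
Product: 20 (7S)-3-{(3E,5E)-7-[(tert-butyldiphenylsilyl)oxy]-6-methyl-3-(propan-2-yl)hepta-3,5-dien-1-yl}-7-methyl-7-{[(triethylsilyl)oxy]methyl}-6,7-dihydrooxepin-2(5H)-one
Conditions: second-generation Hoveyda–Grubbs catalyst (H2IMes)Cl2Ru(=CH-C6H4-2-OiPr) (10 mol%), toluene (2 mM), 80 °C
Reagents that add atoms: none
Why: Ring-closing metathesis initiates at the terminal alkene and closes onto the 1,1-disubstituted acrylate to give the seven-membered lactone, whose ring size enforces the 11Z geometry, while the trisubstituted diene alkenes should stay inert.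

Step 12
Reactants: 20 (7S)-3-{(3E,5E)-7-[(tert-butyldiphenylsilyl)oxy]-6-methyl-3-(propan-2-yl)hepta-3,5-dien-1-yl}-7-methyl-7-{[(triethylsilyl)oxy]methyl}-6,7-dihydrooxepin-2(5H)-one
Product: 21 (7S)-3-{(3E,5E)-7-[(tert-butyldiphenylsilyl)oxy]-6-methyl-3-(propan-2-yl)hepta-3,5-dien-1-yl}-7-(hydroxymethyl)-7-methyl-6,7-dihydrooxepin-2(5H)-one
Conditions: PPTS (0.2 equiv), MeOH/CH2Cl2 (1:1), 0 °C
Reagents that add atoms: none
Why: Mildly acidic methanolysis removes the triethylsilyl ether selectively beside the tert-butyldiphenylsilyl ether, and the absence of base should avoid a 1,2-acyl shift of the lactone to the freed primary hydroxyl.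

Step 13
Reactants: 21 (7S)-3-{(3E,5E)-7-[(tert-butyldiphenylsilyl)oxy]-6-methyl-3-(propan-2-yl)hepta-3,5-dien-1-yl}-7-(hydroxymethyl)-7-methyl-6,7-dihydrooxepin-2(5H)-one
Product: 22 (2S)-6-{(3E,5E)-7-[(tert-butyldiphenylsilyl)oxy]-6-methyl-3-(propan-2-yl)hepta-3,5-dien-1-yl}-2-methyl-7-oxo-2,3,4,7-tetrahydrooxepine-2-carbaldehyde
Conditions: Dess–Martin periodinane (1.5 equiv), NaHCO3, CH2Cl2, 0 → 23 °C (21 used at once)
Reagents that add atoms: none
Why: Dess–Martin oxidation gives the C7 aldehyde under buffered conditions, and since its α-carbon (C8) is quaternary it cannot epimerise.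

Step 14
Reactants: 22 (2S)-6-{(3E,5E)-7-[(tert-butyldiphenylsilyl)oxy]-6-methyl-3-(propan-2-yl)hepta-3,5-dien-1-yl}-2-methyl-7-oxo-2,3,4,7-tetrahydrooxepine-2-carbaldehyde; 23 tert-butyl diazoacetate
Product: 24 tert-butyl 3-[(2S)-6-{(3E,5E)-7-[(tert-butyldiphenylsilyl)oxy]-6-methyl-3-(propan-2-yl)hepta-3,5-dien-1-yl}-2-methyl-7-oxo-2,3,4,7-tetrahydrooxepin-2-yl]-3-oxopropanoate
Conditions: SnCl2 (10 mol%), CH2Cl2, 23 °C
Reagents that add atoms: none
Why: Roskamp homologation (Lewis-acid-promoted addition of the diazo ester to the aldehyde, 1,2-hydride shift, loss of N2) installs C6 and the ester carbon as a β-keto ester without any enolate that could attack the lactone.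

Step 15
Reactants: 24 tert-butyl 3-[(2S)-6-{(3E,5E)-7-[(tert-butyldiphenylsilyl)oxy]-6-methyl-3-(propan-2-yl)hepta-3,5-dien-1-yl}-2-methyl-7-oxo-2,3,4,7-tetrahydrooxepin-2-yl]-3-oxopropanoate
Product: 25 tert-butyl 3-[(2S)-6-{(3E,5E)-7-hydroxy-6-methyl-3-(propan-2-yl)hepta-3,5-dien-1-yl}-2-methyl-7-oxo-2,3,4,7-tetrahydrooxepin-2-yl]-3-oxopropanoate
Conditions: HF·pyridine, pyridine, THF, 0 → 23 °C
Reagents that add atoms: none
Why: Buffered fluoride desilylation frees the C5 hydroxyl while keeping the γ-acyloxy β-keto ester un-enolised, so no enolate attack on the lactone carbonyl is expected.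

Step 16
Reactants: 25 tert-butyl 3-[(2S)-6-{(3E,5E)-7-hydroxy-6-methyl-3-(propan-2-yl)hepta-3,5-dien-1-yl}-2-methyl-7-oxo-2,3,4,7-tetrahydrooxepin-2-yl]-3-oxopropanoate
Product: 27 (8S)-16-membered dienyl β-keto lactone (C5–O–C(=O)–C6H2–C7(=O)–C8 link, ring counted through C9–C11, ε-lactone and (1E,3E)-diene intact), via acylketene 26 (not isolated)
Conditions: toluene, 110 °C, syringe-pump addition (final 1 mM)
Reagents that add atoms: none
Why: Thermal loss of tert-butanol from the tert-butyl β-keto ester gives an acylketene that the primary dienylic alcohol should trap intramolecularly at high dilution (acylketene macrolactonisation), closing the temporary 16-membered ring below the temperature of a Carroll rearrangement.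

Step 17
Reactants: 27 (8S)-16-membered dienyl β-keto lactone
Product: 28 (1E,3E,11Z,8S)-7-oxocembra-1,3,11-trien-20,8-olide
Conditions: Pd(PPh3)4 (10 mol%), degassed THF (2 mM), 50 °C
Reagents that add atoms: none
Why: Proposed new method: zerovalent palladium should ionise the dienylic C5–O bond of 27 to a π-pentadienylpalladium cation that stays tethered to its β-keto carboxylate counter-ion; loss of CO2 (or C-allylation at C6 followed by decarboxylation of the β-keto acid) gives the C7 enolate, which recombines with the allyl terminus C5, so that the ester tether is excised and the 16-membered lactone contracts to the 14-membered carbocycle. The closest known reaction type is the Tsuji–Saegusa (Carroll-type) decarboxylative allylation of acyclic allyl β-keto esters, together with palladium-catalysed Tsuji–Trost macrocyclisation of β-keto esters onto allylic esters; the new element is its use as a ring contraction of a macrocyclic dienyl β-keto lactone. The 14-membered ring is closed in the endo mode, by attack at the distal, unsubstituted allyl terminus C5, which keeps all three allyl carbons in the ring and regenerates the conjugated C3=C4 alkene; attack at C3 (exo mode, 12-membered ring, skipped diene) or at the fully substituted C1 is disfavoured sterically and by loss of conjugation. No stereocentre is formed; the 3E geometry is retained because the E-ester gives the syn π-allyl and C1=C2 lies outside the reacting allyl unit. The step needs intramolecular over intermolecular recombination and C- over O-allylation: both partners are born on one chain at 2 mM, the enolate can form only at C6 because C8 is quaternary, and the neutral conditions spare the unsaturated ε-lactone and the C8 stereocentre.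

Step 18
Reactants: 28 (1E,3E,11Z,8S)-7-oxocembra-1,3,11-trien-20,8-olide
Product: 29 (1E,3E,11Z,7R,8S)-7-hydroxycembra-1,3,11-trien-20,8-olide
Conditions: (S)-2-methyl-CBS-oxazaborolidine (0.5 equiv), catecholborane (2 equiv), toluene, −78 → −40 °C; MeOH
Reagents that add atoms: none
Why: Corey–Bakshi–Shibata reduction under reagent control, with the quaternary C8 as the large and C6H2 as the small ketone substituent, should deliver hydride to the face that gives the 7R alcohol (the same sense as acetophenone to the R alcohol), catecholborane sparing the diene and the lactone.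

Step 19
Reactants: 29 (1E,3E,11Z,7R,8S)-7-hydroxycembra-1,3,11-trien-20,8-olide
Product: 30 (1E,3E,11Z,7R,8S)-7-acetoxycembra-1,3,11-trien-20,8-olide (CNP0291129.1)
Conditions: Ac2O, DMAP (cat.), pyridine, CH2Cl2, 23 °C
Reagents that add atoms: acetic anhydride, CC(=O)OC(C)=O
Why: DMAP-catalysed acetylation of the secondary C7 alcohol proceeds with retention and completes the target.

**Compound list**

1 | (R)-2-methylglycidol, [(2R)-2-methyloxiran-2-yl]methanol | OC[C@]1(C)CO1 | starting material
2 | allylmagnesium bromide | C=CC[Mg]Br | starting material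
3 | (2S)-2-methylhex-5-ene-1,2-diol | C=CCC[C@](C)(O)CO | intermediate
4 | (2S)-2-methyl-1-[(triethylsilyl)oxy]hex-5-en-2-ol | C=CCC[C@](C)(O)CO[Si](CC)(CC)CC | intermediate
5 | prop-2-yn-1-ol | C#CCO | starting material
6 | alkenylalane, {(E)-3-[(dimethylalumanyl)oxy]-2-methylprop-1-en-1-yl}dimethylalumane | C[Al](C)OC/C(C)=C/[Al](C)C | intermediate
7 | (E)-3-iodo-2-methylprop-2-en-1-ol | OC/C(C)=C/I | intermediate
8 | tert-butyl{[(E)-3-iodo-2-methylprop-2-en-1-yl]oxy}diphenylsilane | CC(C)(C)[Si](OC/C(C)=C/I)(c1ccccc1)c1ccccc1 | intermediate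
9 | 3-methylbut-1-yne | CC(C)C#C | starting material
10 | alkenyldibromoborane, dibromo[(Z)-2-bromo-3-methylbut-1-en-1-yl]borane | CC(C)/C(Br)=C/B(Br)Br | intermediate
11 | 2-[(Z)-2-bromo-3-methylbut-1-en-1-yl]-4,4,5,5-tetramethyl-1,3,2-dioxaborolane | CC(C)/C(Br)=C/B1OC(C)(C)C(C)(C)O1 | intermediate
12 | (4-bromobut-1-yn-1-yl)trimethylsilane | C[Si](C)(C)C#CCCBr | starting material
13 | alkylzinc bromide, bromo[4-(trimethylsilyl)but-3-yn-1-yl]zinc | C[Si](C)(C)C#CCC[Zn]Br | intermediate
14 | 4,4,5,5-tetramethyl-2-[(E)-2-(propan-2-yl)-6-(trimethylsilyl)hex-1-en-5-yn-1-yl]-1,3,2-dioxaborolane | C[Si](C)(C)C#CCC/C(C(C)C)=C\B1OC(C)(C)C(C)(C)O1 | intermediate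
15 | tert-butyl{[(2E,4E)-2-methyl-5-(propan-2-yl)-9-(trimethylsilyl)nona-2,4-dien-8-yn-1-yl]oxy}diphenylsilane | C[Si](C)(C)C#CCC/C(C(C)C)=C\C=C(C)\CO[Si](c1ccccc1)(c1ccccc1)C(C)(C)C | intermediate
16 | tert-butyl{[(2E,4E)-2-methyl-5-(propan-2-yl)nona-2,4-dien-8-yn-1-yl]oxy}diphenylsilane | C#CCC/C(C(C)C)=C\C=C(C)\CO[Si](c1ccccc1)(c1ccccc1)C(C)(C)C | intermediate
17 | (5E,7E)-9-[(tert-butyldiphenylsilyl)oxy]-8-methyl-2-methylidene-5-(propan-2-yl)nona-5,7-dienoic acid | C=C(C(=O)O)CC/C(C(C)C)=C\C=C(C)\CO[Si](c1ccccc1)(c1ccccc1)C(C)(C)C | intermediate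
18 | acid chloride of 17, (5E,7E)-9-[(tert-butyldiphenylsilyl)oxy]-8-methyl-2-methylidene-5-(propan-2-yl)nona-5,7-dienoyl chloride | C=C(C(=O)Cl)CC/C(C(C)C)=C\C=C(C)\CO[Si](c1ccccc1)(c1ccccc1)C(C)(C)C | intermediate
19 | (2S)-2-methyl-1-[(triethylsilyl)oxy]hex-5-en-2-yl (5E,7E)-9-[(tert-butyldiphenylsilyl)oxy]-8-methyl-2-methylidene-5-(propan-2-yl)nona-5,7-dienoate | C=CCC[C@](C)(OC(=O)C(=C)CC/C(C(C)C)=C\C=C(C)\CO[Si](c1ccccc1)(c1ccccc1)C(C)(C)C)CO[Si](CC)(CC)CC | intermediate
20 | (7S)-3-{(3E,5E)-7-[(tert-butyldiphenylsilyl)oxy]-6-methyl-3-(propan-2-yl)hepta-3,5-dien-1-yl}-7-methyl-7-{[(triethylsilyl)oxy]methyl}-6,7-dihydrooxepin-2(5H)-one | C[C@@]1(CO[Si](CC)(CC)CC)CCC=C(CC/C(C(C)C)=C\C=C(C)\CO[Si](c2ccccc2)(c2ccccc2)C(C)(C)C)C(=O)O1 | intermediate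
21 | (7S)-3-{(3E,5E)-7-[(tert-butyldiphenylsilyl)oxy]-6-methyl-3-(propan-2-yl)hepta-3,5-dien-1-yl}-7-(hydroxymethyl)-7-methyl-6,7-dihydrooxepin-2(5H)-one | C[C@@]1(CO)CCC=C(CC/C(C(C)C)=C\C=C(C)\CO[Si](c2ccccc2)(c2ccccc2)C(C)(C)C)C(=O)O1 | intermediate
22 | (2S)-6-{(3E,5E)-7-[(tert-butyldiphenylsilyl)oxy]-6-methyl-3-(propan-2-yl)hepta-3,5-dien-1-yl}-2-methyl-7-oxo-2,3,4,7-tetrahydrooxepine-2-carbaldehyde | C[C@@]1(C=O)CCC=C(CC/C(C(C)C)=C\C=C(C)\CO[Si](c2ccccc2)(c2ccccc2)C(C)(C)C)C(=O)O1 | intermediate
23 | tert-butyl diazoacetate | CC(C)(C)OC(=O)C=[N+]=[N-] | starting material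
24 | tert-butyl 3-[(2S)-6-{(3E,5E)-7-[(tert-butyldiphenylsilyl)oxy]-6-methyl-3-(propan-2-yl)hepta-3,5-dien-1-yl}-2-methyl-7-oxo-2,3,4,7-tetrahydrooxepin-2-yl]-3-oxopropanoate | C[C@@]1(C(=O)CC(=O)OC(C)(C)C)CCC=C(CC/C(C(C)C)=C\C=C(C)\CO[Si](c2ccccc2)(c2ccccc2)C(C)(C)C)C(=O)O1 | intermediate
25 | tert-butyl 3-[(2S)-6-{(3E,5E)-7-hydroxy-6-methyl-3-(propan-2-yl)hepta-3,5-dien-1-yl}-2-methyl-7-oxo-2,3,4,7-tetrahydrooxepin-2-yl]-3-oxopropanoate | C[C@@]1(C(=O)CC(=O)OC(C)(C)C)CCC=C(CC/C(C(C)C)=C\C=C(C)\CO)C(=O)O1 | intermediate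
26 | acylketene of 25 (the C7 acyl group carries CH=C=O in place of CH2CO2tBu, C5–OH free) | C[C@@]1(C(=O)C=C=O)CCC=C(CC/C(C(C)C)=C\C=C(C)\CO)C(=O)O1 | intermediate
27 | (8S)-16-membered dienyl β-keto lactone (C5–O–C(=O)–C6H2–C7(=O)–C8 link, ring counted through C9–C11, fused to the ε-lactone, (1E,3E)-diene) | C[C@@]12CCC=C(CC/C(C(C)C)=C\C=C(C)\COC(=O)CC2=O)C(=O)O1 | intermediate
28 | (1E,3E,11Z,8S)-7-oxocembra-1,3,11-trien-20,8-olide | C[C@@]12CCC=C(CC/C(C(C)C)=C\C=C(C)\CCC2=O)C(=O)O1 | intermediate
29 | (1E,3E,11Z,7R,8S)-7-hydroxycembra-1,3,11-trien-20,8-olide | C[C@@]12CCC=C(CC/C(C(C)C)=C\C=C(C)\CC[C@H]2O)C(=O)O1 | intermediate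
30 | (1E,3E,11Z,7R,8S)-7-acetoxycembra-1,3,11-trien-20,8-olide (CNP0291129.1) | CC(=O)O[C@@H]1CC/C(C)=C/C=C(/C(C)C)CCC2=CCC[C@]1(C)OC2=O | target

**Step count and risks**

Total step count: 19. Longest linear sequence: 15 steps (steps 5 to 19, from 9 to 30).

Steps most likely to fail:

1. Step 17 (Proposed new method). What may go wrong: recombination of the ion pair between molecules (oligomers), recombination at C3 instead of C5, or β-hydride loss from the π-allyl with protonation of the enolate. The fallback uses known chemistry and sets out from 25. Methyl chloroformate and pyridine (CH2Cl2, 0 °C) should give the dienyl methyl carbonate F1. Pd(PPh3)4 (THF, 2 mM, 60 °C) should then effect a conventional intramolecular Tsuji–Trost alkylation of the π-pentadienyl complex by the β-keto ester carbon, closing the same C5–C6 bond to the 14-membered tert-butyl β-keto ester F2 (C6 epimers). Trifluoroacetic acid (CH2Cl2, 0 °C) should cleave the tert-butyl ester to the β-keto acid F3, which decarboxylates on warming and rejoins the route at 28.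

2. Step 18. What may go wrong: poor facial selectivity if the catalyst is mismatched with the substrate, since the polar Felkin–Anh model (lactone oxygen anti to the hydride) and peripheral attack on the macrocycle may both favour the other face. The fallback sets out from 28. Substrate-controlled reduction (NaBH4, CeCl3·7H2O, MeOH, −78 °C) is expected to favour the (7S)-alcohol F4. A Mitsunobu reaction with acetic acid (PPh3, diisopropyl azodicarboxylate, AcOH, toluene, 0 → 23 °C) should then invert C7 and install the acetate in one operation, rejoining the route at 30.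

3. Step 9. What may go wrong: loss of regiocontrol in the hydropalladation (linear acid), isomerisation of the diene by palladium hydride, or cleavage of the dienylic silyl ether by formic acid. The fallback sets out from 16. Copper-catalysed α-selective protoboration ((SIMes)CuCl, NaOtBu, bis(pinacolato)diboron, MeOH, THF, −50 → 23 °C) should give the 1,1-disubstituted alkenylboronate F5. Copper-catalysed carboxylation with CO2 ((IPr)CuCl, KOtBu, CO2 at 1 atm, THF, 70 °C; acidic work-up) should then give the acrylic acid, rejoining the route at 17.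

Further compounds
F1 | step 17 | tert-butyl 3-[(2S)-6-{(3E,5E)-7-[(methoxycarbonyl)oxy]-6-methyl-3-(propan-2-yl)hepta-3,5-dien-1-yl}-2-methyl-7-oxo-2,3,4,7-tetrahydrooxepin-2-yl]-3-oxopropanoate | C[C@@]1(C(=O)CC(=O)OC(C)(C)C)CCC=C(CC/C(C(C)C)=C\C=C(C)\COC(=O)OC)C(=O)O1
F2 | step 17 | tert-butyl (1E,3E,11Z,8S)-7-oxocembra-1,3,11-trien-20,8-olide-6-carboxylate (C6 epimers) | C[C@@]12CCC=C(CC/C(C(C)C)=C\C=C(C)\CC(C(=O)OC(C)(C)C)C2=O)C(=O)O1
F3 | step 17 | (1E,3E,11Z,8S)-7-oxocembra-1,3,11-trien-20,8-olide-6-carboxylic acid (C6 epimers) | C[C@@]12CCC=C(CC/C(C(C)C)=C\C=C(C)\CC(C(=O)O)C2=O)C(=O)O1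
F4 | step 18 | (1E,3E,11Z,7S,8S)-7-hydroxycembra-1,3,11-trien-20,8-olide | C[C@@]12CCC=C(CC/C(C(C)C)=C\C=C(C)\CC[C@@H]2O)C(=O)O1
F5 | step 9 | tert-butyl{[(2E,4E)-2-methyl-5-(propan-2-yl)-8-(4,4,5,5-tetramethyl-1,3,2-dioxaborolan-2-yl)nona-2,4,8-trien-1-yl]oxy}diphenylsilane | C=C(B1OC(C)(C)C(C)(C)O1)CC/C(C(C)C)=C\C=C(C)\CO[Si](c1ccccc1)(c1ccccc1)C(C)(C)C
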